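**Retrosynthetic overview**

1. Rhodisin is two (−)-epigallocatechin gallate units joined C4(upper)–C8(lower). The last disconnections are the sixteen benzyl ethers, the upper C3 gallate ester and the interflavan C4–C8 bond (flavan-4-yl cation plus octa-O-benzyl-(−)-epigallocatechin gallate, itself made from (−)-epigallocatechin by penta-O-benzylation and galloylation).
2. Ring C of the upper unit is built by a (3+3) annulation of 3,5-bis(benzyloxy)phenol (ring A) with a cis-2,3-epoxy aldehyde (C2–C3–C4 carrying ring B). C4a–C4 and O1–C2 form in one titanium-mediated operation to give a 2,3-cis-flavan-3,4-diol.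
3. Enabling feature: ring A is a symmetric 3,5-dioxygenated phenol, so O1 and either of its two equivalent ortho carbons (C4a) form a 1,3-O,C-bis-nucleophile. C2 (benzylic to ring B) and C4 flank the oxygen-bearing C3 and can be offered as a 1,3-bis-electrophile, an aldehyde at C4 and a cis-epoxide across C2–C3.
4. Stereochemistry: one catalytic event (Sharpless epoxidation of a Z-cinnamyl alcohol) sets C3 and C2, C2 is inverted stereospecifically in the annulation, and C4 is relayed from C3 (3,4-trans) in the coupling. The two centres of the lower unit are bought with (−)-epigallocatechin.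
5. Ring order: rings A and B and the whole lower flavan skeleton are bought; the only ring formed is ring C of the upper unit (step 5).

Key step: step 5

Remark: flavan numbering (O1, C2, C3, C4, C4a, C8a; rings A, B, C) is used for the upper unit. C4 of diol 10 is carried as an epimer mixture because it is ionised in step 8. Compounds 1, 2, 7, 11 and 13 are taken as commercial.

**Route**

Step 1
Reactants: 1 3,4,5-tris(benzyloxy)benzaldehyde; 2 methyl bis(2,2,2-trifluoroethyl)phosphonoacetate
Product: 3 methyl (Z)-3-[3,4,5-tris(benzyloxy)phenyl]prop-2-enoate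
Conditions: KN(SiMe3)2, 18-crown-6, THF, −78 °C
Reagents that add atoms: none
Why: Still–Gennari variant of the Horner–Wadsworth–Emmons olefination, in which the electron-poor phosphonate and the dissociated potassium enolate give fast, kinetically controlled elimination to the Z-enoate with aromatic aldehydes; no stereocentre is formed, only the Z geometry that later becomes the cis-epoxide.

Step 2
Reactants: 3 methyl (Z)-3-[3,4,5-tris(benzyloxy)phenyl]prop-2-enoate
Product: 4 (Z)-3-[3,4,5-tris(benzyloxy)phenyl]prop-2-en-1-ol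
Conditions: iBu2AlH (2.2 equiv), CH2Cl2, −78 °C; aq. potassium sodium tartrate
Reagents that add atoms: none
Why: 1,2-reduction of an enoate with iBu2AlH at low temperature should give the allylic alcohol without Z-to-E isomerisation and without touching the benzyl ethers.

Step 3
Reactants: 4 (Z)-3-[3,4,5-tris(benzyloxy)phenyl]prop-2-en-1-ol
Product: 5 [(2R,3S)-3-[3,4,5-tris(benzyloxy)phenyl]oxiran-2-yl]methanol (cis-epoxide)
Conditions: Ti(OiPr)4 (0.2 equiv), D-(−)-diethyl tartrate (0.26 equiv), tBuOOH (2 equiv), 4 Å molecular sieves, CH2Cl2, −20 °C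
Reagents that add atoms: tert-butyl hydroperoxide CC(C)(C)OO
Why: Sharpless asymmetric epoxidation, in which the allylic hydroxyl binds the titanium tartrate catalyst and D-(−)-diethyl tartrate directs syn oxygen transfer to the face that gives the (2R)-epoxide, so both epoxide carbons (the later C3 and C2 of ring C) are set in one catalytic event as the cis-(2R,3S) isomer.

Step 4
Reactants: 5 [(2R,3S)-3-[3,4,5-tris(benzyloxy)phenyl]oxiran-2-yl]methanol
Product: 6 (2S,3S)-3-[3,4,5-tris(benzyloxy)phenyl]oxirane-2-carbaldehyde (cis; same spatial arrangement as 5, the C2 descriptor changes only because CHO outranks the ring carbon)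
Conditions: nPr4N[RuO4] (5 mol%), N-methylmorpholine N-oxide (1.5 equiv), 4 Å molecular sieves, CH2Cl2, 0 °C to rt
Reagents that add atoms: none
Why: Ley–Griffith oxidation under neutral conditions should convert the primary alcohol into the aldehyde without opening the acid-sensitive aryl epoxide and without epimerising the alpha carbon, whose enolisation is disfavoured by ring strain.

Step 5
Reactants: 6 (2S,3S)-3-[3,4,5-tris(benzyloxy)phenyl]oxirane-2-carbaldehyde; 7 3,5-bis(benzyloxy)phenol
Product: 10 (2R,3R)-5,7-bis(benzyloxy)-2-[3,4,5-tris(benzyloxy)phenyl]-3,4-dihydro-2H-chromene-3,4-diol (C4 epimer mixture), via aryloxytitanium triisopropoxide 8 (not isolated), via titanium-bound epoxy carbinol 9 (not isolated)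
Conditions: 7, Ti(OiPr)4 (1.1 equiv), toluene, rt, then removal of iPrOH in vacuo; 6 (1.0 equiv), CH2Cl2, −20 °C to rt, then 35 °C; aq. potassium sodium tartrate
Reagents that add atoms: none
Why: Proposed new method: the aryloxytitanium reagent 8 binds the aldehyde oxygen of 6 and delivers its ortho carbon to the carbonyl carbon through a six-membered cyclic transition state (ortho-specific hydroxyalkylation, closest known type: magnesium and titanium phenolates with alpha-oxygenated aldehydes), which forms C4a–C4 and leaves the 2,3-epoxy alcohol 9 held on the same tetravalent titanium through its phenolate and C4 alkoxide. That titanium then activates the epoxide as in the titanium isopropoxide-mediated C-3 opening of 2,3-epoxy alcohols, and the phenolic oxygen attacks the benzylic epoxide carbon (closest known type: phenol–epoxide cyclisations used for flavan-3-ols), which forms O1–C2. Ring C is closed by a 6-endo-tet SN2 epoxide opening. C3 keeps the epoxide C–O bond and its configuration from step 3, C2 is set by inversion at the epoxide carbon so that the cis-epoxide becomes the 2,3-cis (2R,3R) arrangement, and C4 forms as a carbinol epimer mixture that is erased in step 8. The step needs C- over O-attack and ortho over para attack of the phenol, secured by delivery of the titanium-bound aldehyde within the phenolate complex in a non-polar medium and by the symmetry of ring A, which makes both ortho carbons equivalent; the epoxide stays untouched until the carbinol anchors it to titanium. It also needs 6-endo over 5-exo opening and SN2 over SN1 behaviour at C2, secured by the benzylic, chelate-distal position of C2, by the neutral non-protic conditions and by the two meta benzyloxy groups of ring B, which temper cation formation.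

Step 6
Reactants: 11 (−)-epigallocatechin
Product: 12 5,7,3′,4′,5′-penta-O-benzyl-(−)-epigallocatechin (C3 hydroxyl free)
Conditions: BnBr (5.5 equiv), K2CO3 (6 equiv), degassed DMF, N2, 0 °C to rt
Reagents that add atoms: benzyl bromide BrCc1ccccc1
Why: Williamson etherification of the five phenols with K2CO3 in DMF, routine for catechin-type flavan-3-ols, in which the aliphatic C3 hydroxyl is not deprotonated by carbonate and stays free, while the anhydrous, oxygen-free conditions at or below room temperature should suppress C2 epimerisation and oxidation of the pyrogallol ring.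

Step 7
Reactants: 12 5,7,3′,4′,5′-penta-O-benzyl-(−)-epigallocatechin; 13 3,4,5-tris(benzyloxy)benzoic acid
Product: 14 octa-O-benzyl-(−)-epigallocatechin gallate
Conditions: 13 (1.5 equiv), N,N'-dicyclohexylcarbodiimide (DCC), 4-(dimethylamino)pyridine (DMAP), CH2Cl2, rt
Reagents that add atoms: none
Why: Steglich esterification, a standard galloylation of the axial C3 hydroxyl of benzylated 2,3-cis flavan-3-ols, which acylates on oxygen with retention and leaves both stereocentres untouched.

Step 8
Reactants: 10 (2R,3R)-5,7-bis(benzyloxy)-2-[3,4,5-tris(benzyloxy)phenyl]-3,4-dihydro-2H-chromene-3,4-diol; 14 octa-O-benzyl-(−)-epigallocatechin gallate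
Product: 15 5,7,3′,4′,5′-penta-O-benzyl-(−)-epigallocatechin-(4β→8)-octa-O-benzyl-(−)-epigallocatechin 3-O-gallate (upper C3 hydroxyl free)
Conditions: 14 (3 equiv), BF3·OEt2 (0.5 equiv), 4 Å molecular sieves, CH2Cl2, −78 to −20 °C; Et3N quench
Reagents that add atoms: none
Why: Lewis-acid-promoted Friedel–Crafts alkylation of the type used for B-type proanthocyanidins, in which BF3·OEt2 ionises the C4 hydroxyl of either epimer of 10 to a cation stabilised by the 5,7-dioxygenated ring A and C8 of the excess nucleophile 14 adds anti to the quasi-axial C3 hydroxyl of the 2,3-cis ring, so that C4 is set 3,4-trans (4R, 4β) by substrate control.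

Step 9
Reactants: 15 5,7,3′,4′,5′-penta-O-benzyl-(−)-epigallocatechin-(4β→8)-octa-O-benzyl-(−)-epigallocatechin 3-O-gallate; 13 3,4,5-tris(benzyloxy)benzoic acid
Product: 16 hexadeca-O-benzylrhodisin
Conditions: 13 (3 equiv), N,N'-dicyclohexylcarbodiimide (DCC), 4-(dimethylamino)pyridine (DMAP), CH2Cl2, rt
Reagents that add atoms: none
Why: Steglich esterification, a standard galloylation of the hindered axial C3 hydroxyl of flavan-3-ols, which creates no stereocentre and proceeds under conditions that leave the acid-sensitive interflavan bond alone.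

Step 10
Reactants: 16 hexadeca-O-benzylrhodisin
Product: 17 rhodisin
Conditions: H2 (1 atm), Pd(OH)2/C, THF/MeOH/H2O, rt
Reagents that add atoms: none
Why: Global hydrogenolysis of the sixteen benzyl ethers over Pd(OH)2/C under neutral conditions should release all phenols while the two gallate esters, the cyclic benzylic ethers and the interflavan bond stay intact, as in standard proanthocyanidin deprotections.

**Compound list**

1 | 3,4,5-tris(benzyloxy)benzaldehyde | O=Cc1cc(OCc2ccccc2)c(OCc2ccccc2)c(OCc2ccccc2)c1 | starting material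
2 | methyl bis(2,2,2-trifluoroethyl)phosphonoacetate | COC(=O)CP(=O)(OCC(F)(F)F)OCC(F)(F)F | starting material
3 | methyl (Z)-3-[3,4,5-tris(benzyloxy)phenyl]prop-2-enoate | COC(=O)/C=C\c1cc(OCc2ccccc2)c(OCc2ccccc2)c(OCc2ccccc2)c1 | intermediate
4 | (Z)-3-[3,4,5-tris(benzyloxy)phenyl]prop-2-en-1-ol | OC/C=C\c1cc(OCc2ccccc2)c(OCc2ccccc2)c(OCc2ccccc2)c1 | intermediate
5 | [(2R,3S)-3-[3,4,5-tris(benzyloxy)phenyl]oxiran-2-yl]methanol | OC[C@H]1O[C@H]1c1cc(OCc2ccccc2)c(OCc2ccccc2)c(OCc2ccccc2)c1 | intermediate
6 | (2S,3S)-3-[3,4,5-tris(benzyloxy)phenyl]oxirane-2-carbaldehyde | O=C[C@H]1O[C@H]1c1cc(OCc2ccccc2)c(OCc2ccccc2)c(OCc2ccccc2)c1 | intermediate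
7 | 3,5-bis(benzyloxy)phenol | Oc1cc(OCc2ccccc2)cc(OCc2ccccc2)c1 | starting material
8 | [3,5-bis(benzyloxy)phenoxy]tri(propan-2-yloxy)titanium | CC(C)O[Ti](OC(C)C)(OC(C)C)Oc1cc(OCc2ccccc2)cc(OCc2ccccc2)c1 | intermediate
9 | [2,4-bis(benzyloxy)-6-hydroxyphenyl]{(2R,3S)-3-[3,4,5-tris(benzyloxy)phenyl]oxiran-2-yl}methanol (formed as its titanium chelate, drawn titanium-free, carbinol epimers) | Oc1cc(OCc2ccccc2)cc(OCc2ccccc2)c1C(O)[C@H]1O[C@H]1c1cc(OCc2ccccc2)c(OCc2ccccc2)c(OCc2ccccc2)c1 | intermediate
10 | (2R,3R)-5,7-bis(benzyloxy)-2-[3,4,5-tris(benzyloxy)phenyl]-3,4-dihydro-2H-chromene-3,4-diol (C4 epimer mixture) | O[C@@H]1C(O)c2c(OCc3ccccc3)cc(OCc3ccccc3)cc2O[C@@H]1c1cc(OCc2ccccc2)c(OCc2ccccc2)c(OCc2ccccc2)c1 | intermediate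
11 | (−)-epigallocatechin, (2R,3R) | O[C@@H]1Cc2c(O)cc(O)cc2O[C@@H]1c1cc(O)c(O)c(O)c1 | starting material
12 | 5,7,3′,4′,5′-penta-O-benzyl-(−)-epigallocatechin, (2R,3R), C3 hydroxyl free | O[C@@H]1Cc2c(OCc3ccccc3)cc(OCc3ccccc3)cc2O[C@@H]1c1cc(OCc2ccccc2)c(OCc2ccccc2)c(OCc2ccccc2)c1 | intermediate
13 | 3,4,5-tris(benzyloxy)benzoic acid | O=C(O)c1cc(OCc2ccccc2)c(OCc2ccccc2)c(OCc2ccccc2)c1 | starting material
14 | octa-O-benzyl-(−)-epigallocatechin gallate | O=C(O[C@@H]1Cc2c(OCc3ccccc3)cc(OCc3ccccc3)cc2O[C@@H]1c1cc(OCc2ccccc2)c(OCc2ccccc2)c(OCc2ccccc2)c1)c1cc(OCc2ccccc2)c(OCc2ccccc2)c(OCc2ccccc2)c1 | intermediate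
15 | 5,7,3′,4′,5′-penta-O-benzyl-(−)-epigallocatechin-(4β→8)-octa-O-benzyl-(−)-epigallocatechin 3-O-gallate, upper unit (2R,3R,4R) with free C3 hydroxyl | O[C@@H]1[C@@H](c2c(OCc4ccccc4)cc(OCc4ccccc4)c3c2O[C@H](c2cc(OCc4ccccc4)c(OCc4ccccc4)c(OCc4ccccc4)c2)[C@H](OC(=O)c2cc(OCc4ccccc4)c(OCc4ccccc4)c(OCc4ccccc4)c2)C3)c2c(OCc3ccccc3)cc(OCc3ccccc3)cc2O[C@@H]1c1cc(OCc2ccccc2)c(OCc2ccccc2)c(OCc2ccccc2)c1 | intermediate
16 | hexadeca-O-benzylrhodisin | O=C(O[C@@H]1[C@@H](c2c(OCc4ccccc4)cc(OCc4ccccc4)c3c2O[C@H](c2cc(OCc4ccccc4)c(OCc4ccccc4)c(OCc4ccccc4)c2)[C@H](OC(=O)c2cc(OCc4ccccc4)c(OCc4ccccc4)c(OCc4ccccc4)c2)C3)c2c(OCc3ccccc3)cc(OCc3ccccc3)cc2O[C@@H]1c1cc(OCc2ccccc2)c(OCc2ccccc2)c(OCc2ccccc2)c1)c1cc(OCc2ccccc2)c(OCc2ccccc2)c(OCc2ccccc2)c1 | intermediate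
17 | rhodisin | O=C(O[C@@H]1[C@@H](c2c(O)cc(O)c3c2O[C@H](c2cc(O)c(O)c(O)c2)[C@H](OC(=O)c2cc(O)c(O)c(O)c2)C3)c2c(O)cc(O)cc2O[C@@H]1c1cc(O)c(O)c(O)c1)c1cc(O)c(O)c(O)c1 | target

**Step count and risks**

Total step count: 10. Longest linear sequence: 8 steps (steps 1, 2, 3, 4, 5, 8, 9, 10 from aldehyde 1); steps 6 and 7 form a two-step side branch from (−)-epigallocatechin 11.

Steps most likely to fail:

Step 5 (Proposed new method). What may go wrong: ionisation of the electron-rich benzylic carbinol to an ortho-quinone methide followed by diarylmethane formation or oligomerisation, a second hydroxyalkylation at the other ortho carbon, opening of the epoxide by isopropoxide, or 5-exo instead of 6-endo opening. The fallback uses known chemistry only; it sets out from epoxy alcohol 5 and phenol 7 and comes back at diol 10, making the two bonds in separate steps. Titanium isopropoxide-mediated C-3 opening of 5 by the phenolic oxygen of 7 (Ti(OiPr)4, toluene/CH2Cl2, rt to 40 °C, inversion at the benzylic carbon) should give the aryl ether diol (2R,3R)-3-[3,5-bis(benzyloxy)phenoxy]-3-[3,4,5-tris(benzyloxy)phenyl]propane-1,2-diol F1. Chemoselective oxidation of its primary hydroxyl (catalytic 2,2,6,6-tetramethylpiperidine N-oxyl, PhI(OAc)2, CH2Cl2) should give the alpha-hydroxy aldehyde (2S,3R)-3-[3,5-bis(benzyloxy)phenoxy]-2-hydroxy-3-[3,4,5-tris(benzyloxy)phenyl]propanal F2. This is closed without purification by intramolecular Friedel–Crafts hydroxyalkylation ortho to the ether oxygen (MgBr2·OEt2 or catalytic Sc(OTf)3, CH2Cl2, −40 °C) to 10.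

Step 8. What may go wrong: self-condensation of the C4 cation with ring A of a second molecule of 10 or of product 15 (oligomerisation), attack at C6 instead of C8 of 14, and acid-mediated scission of the newly formed interflavan bond. The fallback sets out from 10 and comes back at 15 and replaces hard-acid activation of the hydroxyl by a storable thio donor activated by a soft thiophile. Thiolysis of 10 (PhSH in excess, catalytic BF3·OEt2, CH2Cl2, −40 °C) should give the 3,4-trans thioether (2R,3S,4S)-5,7-bis(benzyloxy)-4-(phenylsulfanyl)-2-[3,4,5-tris(benzyloxy)phenyl]chroman-3-ol F3. Treating F3 with AgBF4 (THF/CH2Cl2, −20 °C) in the presence of 14 should then release the same C4 cation under non-protic conditions and give 15.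

Step 3. What may go wrong: slow and less enantioselective epoxidation of the Z-disubstituted allylic alcohol, and titanium-assisted opening of the electron-rich benzylic epoxide by isopropanol or tartrate. The fallback sets out from enoate 3 and comes back at epoxy alcohol 5. Jacobsen–Katsuki epoxidation of 3 (NaOCl, 4-phenylpyridine N-oxide, catalytic (S,S)-[N,N'-bis(3,5-di-tert-butylsalicylidene)cyclohexane-1,2-diamine]MnCl, a trivalent-manganese complex, CH2Cl2, 0 °C) should give the cis-glycidic ester methyl (2S,3S)-3-[3,4,5-tris(benzyloxy)phenyl]oxirane-2-carboxylate F4. Reduction of the ester with iBu2AlH (2.2 equiv, CH2Cl2, −78 °C) then gives 5.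

Further compounds

F1 | step 5 | (2R,3R)-3-[3,5-bis(benzyloxy)phenoxy]-3-[3,4,5-tris(benzyloxy)phenyl]propane-1,2-diol | OC[C@@H](O)[C@H](Oc1cc(OCc2ccccc2)cc(OCc2ccccc2)c1)c1cc(OCc2ccccc2)c(OCc2ccccc2)c(OCc2ccccc2)c1
F2 | step 5 | (2S,3R)-3-[3,5-bis(benzyloxy)phenoxy]-2-hydroxy-3-[3,4,5-tris(benzyloxy)phenyl]propanal | O=C[C@@H](O)[C@H](Oc1cc(OCc2ccccc2)cc(OCc2ccccc2)c1)c1cc(OCc2ccccc2)c(OCc2ccccc2)c(OCc2ccccc2)c1
F3 | step 8 | (2R,3S,4S)-5,7-bis(benzyloxy)-4-(phenylsulfanyl)-2-[3,4,5-tris(benzyloxy)phenyl]chroman-3-ol | O[C@@H]1[C@@H](Sc2ccccc2)c2c(OCc3ccccc3)cc(OCc3ccccc3)cc2O[C@@H]1c1cc(OCc2ccccc2)c(OCc2ccccc2)c(OCc2ccccc2)c1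
F4 | step 3 | methyl (2S,3S)-3-[3,4,5-tris(benzyloxy)phenyl]oxirane-2-carboxylate | COC(=O)[C@H]1O[C@H]1c1cc(OCc2ccccc2)c(OCc2ccccc2)c(OCc2ccccc2)c1
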